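## Retrosynthetic overview
- **C7=C8, made last:** aldol condensation of the ring ketone with methyl (5Z)-7-oxohept-5-enoate. This brings in C1–C7 with 5Z already in place and gives 7E.
- **C8–C12, the only carbocycle, made once:** conrotatory 4π closure of a 3-chloro-2,5-dioxygenated pentadienyl cation. This is the C12-hydroxylated, C10-chlorinated form of the oxidopentadienyl cation proposed between the coral's 8,9-allene oxide and preclavulone A. A chiral counter-anion sets C12.
- **Source of the cation:** a trisubstituted furan loses its C8 leaving group, takes up water at C12 and opens. The furan O becomes the C9 ketone and the water becomes the C12 hydroxyl.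
- **Building blocks:** the furan comes from 3-chlorofuran, ClCH2OMe (C8) and (Z)-1-bromooct-2-ene (C13–C20) in one flask. The enal comes from a one-flask ozonolysis of cyclohepta-1,3-diene.
- **Ring order:** the purchased furan ring is sacrificed to give the cyclopentenone in step 4. No other ring is made.

Assumption: prostanoid numbering (C1 = ester carbon, C20 = chain end) is used for positions.
Assumption: the (R) antipode of the acid catalyst is taken to give the (4S) ring ketone. The sense is read from the first run, and the equally available (S) antipode is used if it is the reverse.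

## Route

Step 1
Reactants: 1 (Z)-oct-2-en-1-ol
Product: 2 (Z)-1-bromooct-2-ene
Conditions: PBr3 (0.4 equiv), Et2O, −10 → 0 °C
Reagents that add atoms: phosphorus tribromide, BrP(Br)Br
Why: Bromide displaces the phosphite ester formed in situ by SN2 (PBr3 bromination), and at or below 0 °C a primary Z-allylic alcohol reacts without allylic shift or Z/E leakage.

Step 2
Reactants: 3 3-bromofuran
Product: 5 3-chlorofuran, via 3-furyllithium 4 (not isolated)
Conditions: n-BuLi (1.05 equiv), Et2O, −78 °C; C2Cl6 (1.1 equiv), −78 °C → rt; fractional distillation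
Reagents that add atoms: hexachloroethane, ClC(Cl)(Cl)C(Cl)(Cl)Cl
Why: Bromine–lithium exchange below −70 °C, where 3-furyllithium does not isomerise, is followed by electrophilic chlorination with C2Cl6, which gives up Cl+ and collapses to C2Cl4 and LiCl.

Step 3
Reactants: 5 3-chlorofuran; 2 (Z)-1-bromooct-2-ene
Product: 9 3-chloro-2-(methoxymethyl)-5-[(2Z)-oct-2-en-1-yl]furan, via 3-chloro-2-furyllithium 6 (not isolated), via 3-chloro-2-(methoxymethyl)furan 7 (not isolated), via 4-chloro-5-(methoxymethyl)-2-furyllithium 8 (not isolated)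
Conditions: n-BuLi (1.0 equiv), THF, −78 °C; ClCH2OMe (1.0 equiv), −78 → 0 °C; n-BuLi (1.05 equiv), −78 → −20 °C; 2 (1.1 equiv), −78 → 0 °C
Reagents that add atoms: chloromethyl methyl ether, COCCl
Why: In this sequential directed lithiation/alkylation, n-BuLi removes H-2 (flanked by O and Cl, and C–Cl does not exchange), SN2 on ClCH2OMe gives 7, the second n-BuLi removes the only remaining α-H (H-5), and furyllithium 8 displaces the primary allylic bromide by SN2 with the Z alkene untouched.

Step 4
Reactants: 9 3-chloro-2-(methoxymethyl)-5-[(2Z)-oct-2-en-1-yl]furan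
Product: 13 (4S)-2-chloro-4-hydroxy-4-[(2Z)-oct-2-en-1-yl]cyclopent-2-en-1-one, via furfuryl cation 10 (not isolated), via methylene hemiketal 11 (not isolated), via dihydroxypentadienyl cation 12 (not isolated)
Conditions: (R)-3,3'-bis(2,4,6-triisopropylphenyl)-1,1'-binaphthalene-2,2'-diyl N-(trifluoromethylsulfonyl)phosphoramidate, C51H57F3NO5PS (5 mol %), H2O (5 equiv), toluene, 40 °C
Reagents that add atoms: water, O
Why: Proposed new method: the strong chiral acid ionises the furfuryl ether to 10, water adds at the alkyl-bearing C12 to give 11, and this opens to the U-shaped 3-chloro-2,5-dihydroxypentadienyl cation 12 (the C12-oxygenated, C10-chlorinated counterpart of the oxidopentadienyl cation proposed for the coral's allene oxide), which closes C8–C12 by the thermally allowed conrotatory 4π electrocyclisation while its O12–H and O9–H are hydrogen-bonded to the chiral phosphoramidate anion, so that one sense of conrotation and hence the single stereocentre is selected; the racemic process is the Piancatelli rearrangement, known for 5-alkylfurfuryl substrates to give tertiary 4-hydroxycyclopentenones, and the closest asymmetric relatives are the chiral-phosphoric-acid-catalysed aza-Piancatelli rearrangement and the N-triflylphosphoramide-catalysed Nazarov cyclisation.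

Step 5
Reactants: 14 cyclohepta-1,3-diene
Product: 16 methyl (5Z)-7-oxohept-5-enoate, via methoxy hydroperoxide 15 (not isolated)
Conditions: O3 (1.0 equiv), NaHCO3, CH2Cl2/MeOH 5:1, −78 °C; then Ac2O, Et3N, 0 °C → rt; used at once
Reagents that add atoms: ozone, [O-][O+]=O; methanol, CO
Why: In this Criegee ozonolysis with Schreiber end differentiation, the primary ozonide of one ring C=C splits toward the conjugated enal and the saturated carbonyl oxide, MeOH traps the latter as 15, acylation and base-induced fragmentation turn it into the methyl ester, the Z alkene is the untouched ring alkene, and the enal C=C is too electron-poor for a second ozone attack.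

Step 6
Reactants: 13 (4S)-2-chloro-4-hydroxy-4-[(2Z)-oct-2-en-1-yl]cyclopent-2-en-1-one; 16 methyl (5Z)-7-oxohept-5-enoate
Product: 20 chlorovulone I, methyl (5Z,7E,12R,14Z)-10-chloro-12-hydroxy-9-oxoprosta-5,7,10,14-tetraen-1-oate, via dilithium dienolate-alkoxide 17 (not isolated), via lithium aldolate 18 (not isolated), via allylic mesylate 19 (not isolated)
Conditions: LiN(SiMe3)2 (2.2 equiv), THF, −78 °C (13 added to the base); 16 (1.1 equiv), −78 °C; MsCl (1.15 equiv), −78 °C; Et3N (3 equiv), −78 → 0 °C; aq NH4Cl
Reagents that add atoms: none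
Why: In this aldol condensation (directed aldol addition, then E1cB elimination), the base removes O–H and the only enolisable C–H (C8), the dienolate adds 1,2 to the enal, and the less hindered secondary alkoxide is mesylated and lost to give the less strained 7E alkylidene; C12 carries no acidic H and keeps its configuration (the descriptor changes from S to R only because C8 gains CIP rank), and the 5Z alkene takes no part in the bond changes.

## Compound list
1 | (Z)-oct-2-en-1-ol | CCCCC/C=C\CO | starting material
2 | (Z)-1-bromooct-2-ene | CCCCC/C=C\CBr | intermediate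
3 | 3-bromofuran | Brc1ccoc1 | starting material
4 | 3-furyllithium | [Li]c1ccoc1 | intermediate
5 | 3-chlorofuran | Clc1ccoc1 | intermediate
6 | 3-chloro-2-furyllithium | [Li]c1occc1Cl | intermediate
7 | 3-chloro-2-(methoxymethyl)furan | COCc1occc1Cl | intermediate
8 | 4-chloro-5-(methoxymethyl)-2-furyllithium | [Li]c1cc(Cl)c(COC)o1 | intermediate
9 | 3-chloro-2-(methoxymethyl)-5-[(2Z)-oct-2-en-1-yl]furan | CCCCC/C=C\Cc1cc(Cl)c(COC)o1 | intermediate
10 | {3-chloro-5-[(2Z)-oct-2-en-1-yl]furan-2-yl}methyl cation | CCCCC/C=C\Cc1cc(Cl)c([CH2+])o1 | intermediate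
11 | 4-chloro-5-methylidene-2-[(2Z)-oct-2-en-1-yl]-2,5-dihydrofuran-2-ol (either configuration at the hemiketal carbon) | CCCCC/C=C\CC1(O)C=C(Cl)C(=C)O1 | intermediate
12 | O-protonated (3E,7Z)-3-chloro-2-hydroxytrideca-1,3,7-trien-5-one, the U-shaped 3-chloro-2,5-dihydroxypentadienyl cation (C9 and C12 cis on C10=C11) | CCCCC/C=C\CC(=[OH+])/C=C(Cl)\C(O)=C | intermediate
13 | (4S)-2-chloro-4-hydroxy-4-[(2Z)-oct-2-en-1-yl]cyclopent-2-en-1-one | CCCCC/C=C\C[C@@]1(O)C=C(Cl)C(=O)C1 | intermediate
14 | cyclohepta-1,3-diene | C1=CC=CCCC1 | starting material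
15 | (2Z)-7-hydroperoxy-7-methoxyhept-2-enal | O=C/C=C\CCCC(OC)OO | intermediate
16 | methyl (5Z)-7-oxohept-5-enoate | COC(=O)CCC/C=C\C=O | intermediate
17 | dilithium salt of 13 (C12 alkoxide and C9/C8 enolate) | CCCCC/C=C\C[C@@]1(O[Li])C=C(Cl)C(O[Li])=C1 | intermediate
18 | dilithium aldolate, C7–C8 adduct of 17 and 16 (mixture at C7 and C8, C12 fixed) | CCCCC/C=C\C[C@@]1(O[Li])C=C(Cl)C(=O)C1C(O[Li])/C=C\CCCC(=O)OC | intermediate
19 | C7 methanesulfonate of 18 (mixture at C7 and C8, C12 fixed) | CCCCC/C=C\C[C@@]1(O[Li])C=C(Cl)C(=O)C1C(OS(C)(=O)=O)/C=C\CCCC(=O)OC | intermediate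
20 | chlorovulone I, methyl (5Z,7E,12R,14Z)-10-chloro-12-hydroxy-9-oxoprosta-5,7,10,14-tetraen-1-oate | CCCCC/C=C\C[C@@]1(O)C=C(Cl)C(=O)/C1=C/C=C\CCCC(=O)OC | target

## Count and risks
Total step count: 6. Longest linear sequence: 4 (3 → 5 → 9 → 13 → 20, steps 2, 3, 4 and 6).

**Most likely to fail, first: step 4.**
- The cation is primary and deactivated by chlorine.
- The enol of 12 may ketonise to the open ene-dione. From there C13 could enolise instead of C8.
- The level and sense of induction are unknown.

The fallback gives up catalyst control and resolves. Setting out from 9, the rearrangement is run with ZnCl2 in dioxane/water at reflux to give racemic 2-chloro-4-hydroxy-4-[(2Z)-oct-2-en-1-yl]cyclopent-2-en-1-one F1. Its tertiary alcohol is carbamoylated with (R)-1-(naphthalen-1-yl)ethyl isocyanate (CuCl, DMF). The (4S) carbamate F2 is separated on silica from the (4R) carbamate F3, which is discarded. HSiCl3/Et3N then cleaves F2, and the fallback comes back to the route at 13.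

**Second: step 6.**
- The free C12 alkoxide could open by retro-aldol and erode the ee.
- Mesylation has to choose the secondary alkoxide over the tertiary one.
- The Z-enal can isomerise or be deprotonated at C4.
- Some 7Z isomer must be removed by chromatography.

The fallback moves to a Lewis-acid manifold with no alkoxide present. Setting out from 13 and 16, Me3SiOTf/Et3N (CH2Cl2, 0 °C) converts 13 into the bis(trimethylsilyl) dienol ether of 13 F7. A Mukaiyama aldol addition to 16 (BF3·OEt2, CH2Cl2, −78 °C) gives the 12-O-trimethylsilyl aldol F8. MsCl/Et3N takes this through the 12-O-trimethylsilyl C7 mesylate F9 to 12-O-trimethylsilyl chlorovulone I F10. HF·pyridine in MeCN at 0 °C removes the silyl group, and the fallback comes back to the route at 20.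

**Third: step 3.**
- The second lithiation could occur at C4 or at the CH2OMe group, with Wittig rearrangement.
- The allylation could leak to SN2'.

The fallback carries C8 as a carboxylate, which cannot be lithiated laterally. Setting out from 5, n-BuLi and then CO2 give 3-chlorofuran-2-carboxylic acid F4. LiN(iPr)2 (2.1 equiv, THF, −78 °C) removes the acid proton and H-5, and alkylation with 2 gives 3-chloro-5-[(2Z)-oct-2-en-1-yl]furan-2-carboxylic acid F5. LiAlH4 reduces this to {3-chloro-5-[(2Z)-oct-2-en-1-yl]furan-2-yl}methanol F6. NaH/MeI methylates F6, and the fallback comes back to the route at 9.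

## Further compounds
F1 | step 4 | racemic 2-chloro-4-hydroxy-4-[(2Z)-oct-2-en-1-yl]cyclopent-2-en-1-one | CCCCC/C=C\CC1(O)C=C(Cl)C(=O)C1
F2 | step 4 | (1S)-3-chloro-1-[(2Z)-oct-2-en-1-yl]-4-oxocyclopent-2-en-1-yl N-[(1R)-1-(naphthalen-1-yl)ethyl]carbamate, the (4S) carbamate | CCCCC/C=C\C[C@@]1(OC(=O)N[C@H](C)c2cccc3ccccc23)C=C(Cl)C(=O)C1
F3 | step 4 | diastereomer of F2 with the opposite ring carbinol configuration, the (4R) carbamate | CCCCC/C=C\C[C@]1(OC(=O)N[C@H](C)c2cccc3ccccc23)C=C(Cl)C(=O)C1
F4 | step 3 | 3-chlorofuran-2-carboxylic acid | OC(=O)c1occc1Cl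
F5 | step 3 | 3-chloro-5-[(2Z)-oct-2-en-1-yl]furan-2-carboxylic acid | CCCCC/C=C\Cc1cc(Cl)c(C(=O)O)o1
F6 | step 3 | {3-chloro-5-[(2Z)-oct-2-en-1-yl]furan-2-yl}methanol | CCCCC/C=C\Cc1cc(Cl)c(CO)o1
F7 | step 6 | bis(trimethylsilyl) dienol ether of 13 (C12–OSiMe3 and C9–OSiMe3, C8=C9 and C10=C11) | CCCCC/C=C\C[C@@]1(O[Si](C)(C)C)C=C(Cl)C(O[Si](C)(C)C)=C1
F8 | step 6 | 12-O-trimethylsilyl aldol (C7–OH, mixture at C7 and C8) | CCCCC/C=C\C[C@@]1(O[Si](C)(C)C)C=C(Cl)C(=O)C1C(O)/C=C\CCCC(=O)OC
F9 | step 6 | 12-O-trimethylsilyl C7 mesylate (mixture at C7 and C8) | CCCCC/C=C\C[C@@]1(O[Si](C)(C)C)C=C(Cl)C(=O)C1C(OS(C)(=O)=O)/C=C\CCCC(=O)OC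
F10 | step 6 | 12-O-trimethylsilyl chlorovulone I | CCCCC/C=C\C[C@@]1(O[Si](C)(C)C)C=C(Cl)C(=O)/C1=C/C=C\CCCC(=O)OC
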